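**Retrosynthetic overview**
1. The strategy rests on C3 of ring C, the only stereocentre of this (3S)-isoflavan. C3 bears ring B through C1' (ortho to the 2'-OMe, para to O4') and lies between C2 (on O1) and C4 (on C4a of ring A, ortho to O1 and para to O7). C2–C3–C4 is thus a glycidyl unit, ring B a good migrating group, ring A a good nucleophile, and C5' the only free carbon ortho to O4'.
2. Late stage: 7-O-MOM cleavage ⇐ IBX oxidative demethylation of the 3'-OMe beside the free 4'-OH ⇐ aromatic Claisen rearrangement of the 4'-O-prenyl ether (C3' and the para carbon C1' are occupied), which builds the quaternary carbon on C5'.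
3. Key disconnection: C3–C1' and C4–C4a are traced back to a (2S)-1-(ring B)-3-(ring A-oxy)propan-2-yl mesylate. On ionisation ring B moves from C4 to C3 through a phenonium ion and ring A closes ring C on C4.
4. The mesylate is assembled at C4–C1' (the aryllithium of TIPS-protected 2,3-dimethoxyphenol opens an epoxide) and at O1–C2 (Mitsunobu reaction of mono-MOM resorcinol with (R)-glycidol).
5. Ring order: rings A and B are bought as arenes; ring C is the only ring made, in step 6.

Key step: step 6

Remark: isoflavan numbering (O1, C2, C3, C4, C4a–C8a; primed locants for ring B) is used for all intermediates, the open-chain ones included; common reagents are taken as purchasable.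

**Step 1**
Reactants: 1 resorcinol
Product: 2 3-(methoxymethoxy)phenol
Conditions: NaH (1.0 equiv), MOMCl (1.0 equiv), 1 (3 equiv), DMF, 0 °C to rt
Reagents that add atoms: chloromethyl methyl ether (MOMCl), COCCl
Why: Williamson-type O-alkylation of the mono-phenoxide, in which the excess of the symmetric diol should keep the bis-acetal low and unreacted resorcinol is removed by aqueous extraction.

**Step 2**
Reactants: 2 3-(methoxymethoxy)phenol; 3 (R)-glycidol
Product: 4 (S)-2-{[3-(methoxymethoxy)phenoxy]methyl}oxirane
Conditions: PPh3, DIAD, THF, 0 °C to rt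
Reagents that add atoms: none
Why: Mitsunobu etherification, in which the phenol displaces the activated primary hydroxyl at CH2, so O1–C2 forms without touching the epoxide carbon (its spatial arrangement is kept; the descriptor changes from R to S only through the change in priorities).

**Step 3**
Reactants: 5 2,3-dimethoxyphenol
Product: 6 (2,3-dimethoxyphenoxy)triisopropylsilane
Conditions: TIPSCl, imidazole, DMF, rt
Reagents that add atoms: chlorotriisopropylsilane (TIPSCl), CC(C)[Si](Cl)(C(C)C)C(C)C
Why: standard silylation of a phenol; the bulky silyl ether resists organolithium attack, shields the neighbouring ring carbon from metalation and later serves as the para donor of ring B.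

**Step 4**
Reactants: 6 (2,3-dimethoxyphenoxy)triisopropylsilane; 4 (S)-2-{[3-(methoxymethoxy)phenoxy]methyl}oxirane
Product: 8 (2S)-1-[2,3-dimethoxy-4-(triisopropylsilyloxy)phenyl]-3-[3-(methoxymethoxy)phenoxy]propan-2-ol, via aryllithium 7 (not isolated)
Conditions: n-BuLi, THF, 0 °C to rt (no diamine additive); then 4, BF3·OEt2, −78 °C; aq NH4Cl
Reagents that add atoms: none
Why: directed ortho-lithiation beside the outer methoxy group (the site next to the silyl ether is blocked) followed by BF3-promoted SN2 opening of the epoxide at its unsubstituted carbon, which forms C4–C1' and leaves the carbinol stereocentre as set in glycidol; the diamine is omitted because it would bind the Lewis acid.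

**Step 5**
Reactants: 8 (2S)-1-[2,3-dimethoxy-4-(triisopropylsilyloxy)phenyl]-3-[3-(methoxymethoxy)phenoxy]propan-2-ol
Product: 9 (2S)-1-[2,3-dimethoxy-4-(triisopropylsilyloxy)phenyl]-3-[3-(methoxymethoxy)phenoxy]propan-2-yl methanesulfonate
Conditions: MsCl, Et3N, CH2Cl2, 0 °C; used without chromatography
Reagents that add atoms: methanesulfonyl chloride (MsCl), CS(=O)(=O)Cl
Why: O-sulfonylation of the secondary alcohol breaks no bond to carbon, so the (S) configuration is retained.

**Step 6**
Reactants: 9 (2S)-1-[2,3-dimethoxy-4-(triisopropylsilyloxy)phenyl]-3-[3-(methoxymethoxy)phenoxy]propan-2-yl methanesulfonate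
Product: 11 (3S)-3-[2,3-dimethoxy-4-(triisopropylsilyloxy)phenyl]-7-(methoxymethoxy)chromane, via phenonium ion pair 10 (not isolated)
Conditions: 2,6-di-tert-butylpyridine (1.5 equiv), (CF3)2CHOH, 0.01 M, rt to 40 °C
Reagents that add atoms: none
Why: Proposed new method: hexafluoroisopropanol should ionise the secondary sulfonate without trapping the cation, and the departure of mesylate is expected to be assisted by ring B, whose ipso carbon C1' (para to the silyloxy donor, ortho to the 2'-methoxy group) bonds to C3 from the face opposite the leaving group to give the spirocyclopropane phenonium ion 10; ring A, held by the O1–C2 tether, then opens the ion at the primary carbon C4 with its carbon para to the OMOM group and rearomatises by giving a proton to the hindered pyridine. The closest known reaction types are the stereospecific phenonium 1,2-aryl shift of 1-aryl-2-alkyl sulfonates, the capture of phenonium ions by arenes in this solvent and the 6-endo Friedel–Crafts closure of aryl glycidyl ethers to chroman-3-ols, of which the present ion is the all-carbon counterpart. Ring C, the only ring closed, forms in the 6-endo mode (a six-membered aryl-participation transition state reaching the back of the C4–C1' bond), whereas closure at C3 would need the strained five-membered mode at the more hindered carbon, which is also deactivated inductively by O1. The new C3–C1' bond is the only stereochemical event: one backside displacement inverts the (2S)-mesylate carbon and should give the (3S)-isoflavan, because mesylate return re-forms the same chiral ion and an open cation at C3 is disfavoured beside the C2–O1 bond. The selectivities needed are C4 over C3 attack (tether length, sterics, induction) and attack through the ring-A carbon para rather than ortho to OMOM (crowding between the two ring-A oxygens); high dilution limits intermolecular capture, and with no good nucleophile present the reversible participation of the 2'-methoxy oxygen should not end in demethylation.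

**Step 7**
Reactants: 11 (3S)-3-[2,3-dimethoxy-4-(triisopropylsilyloxy)phenyl]-7-(methoxymethoxy)chromane
Product: 12 (3S)-3-(4-hydroxy-2,3-dimethoxyphenyl)-7-(methoxymethoxy)chromane
Conditions: n-Bu4NF, THF, 0 °C; water work-up
Reagents that add atoms: none
Why: fluoride-induced cleavage of the aryl silyl ether, driven by the Si–F bond and the phenoxide leaving group, while the MOM acetal and the methyl ethers are inert to fluoride.

**Step 8**
Reactants: 12 (3S)-3-(4-hydroxy-2,3-dimethoxyphenyl)-7-(methoxymethoxy)chromane; 13 prenyl bromide (1-bromo-3-methylbut-2-ene)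
Product: 14 (3S)-3-[2,3-dimethoxy-4-(3-methylbut-2-enyloxy)phenyl]-7-(methoxymethoxy)chromane
Conditions: K2CO3, acetone, reflux
Reagents that add atoms: none
Why: Williamson ether synthesis, the phenoxide attacking the primary allylic bromide by SN2 at its unsubstituted terminus.

**Step 9**
Reactants: 14 (3S)-3-[2,3-dimethoxy-4-(3-methylbut-2-enyloxy)phenyl]-7-(methoxymethoxy)chromane
Product: 16 (3S)-3-[4-hydroxy-2,3-dimethoxy-5-(2-methylbut-3-en-2-yl)phenyl]-7-(methoxymethoxy)chromane, via ortho-dienone 15 (not isolated)
Conditions: N,N-diethylaniline, 190–200 °C, argon, sealed tube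
Reagents that add atoms: none
Why: aromatic Claisen rearrangement, whose [3,3] shift joins the dimethyl-substituted allyl terminus to C5' (the methoxy-bearing C3' and the substituted para carbon C1' cannot end in a phenol) before dienone 15 tautomerises to the 1,1-dimethylallyl phenol; the basic solvent should suppress acid-catalysed cyclisation of the product.

**Step 10**
Reactants: 16 (3S)-3-[4-hydroxy-2,3-dimethoxy-5-(2-methylbut-3-en-2-yl)phenyl]-7-(methoxymethoxy)chromane
Product: 18 (3S)-3-[3,4-dihydroxy-2-methoxy-5-(2-methylbut-3-en-2-yl)phenyl]-7-(methoxymethoxy)chromane, via ortho-quinone 17 (not isolated)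
Conditions: IBX (1.1 equiv), DMF, rt; then aq Na2S2O4, rt
Reagents that add atoms: 2-iodoxybenzoic acid (IBX), O=C1OI(=O)(O)c2ccccc12
Why: IBX-mediated oxidative demethylation of a 2-methoxyphenol, in which the phenol binds to iodine, oxygen is delivered to the only accessible ortho carbon C3' (C5' carries the quaternary group), methanol is lost to give ortho-quinone 17 and dithionite reduces it to the catechol; the 2'-methoxy group is not ortho to the phenol and ring A has no free hydroxyl.

**Step 11**
Reactants: 18 (3S)-3-[3,4-dihydroxy-2-methoxy-5-(2-methylbut-3-en-2-yl)phenyl]-7-(methoxymethoxy)chromane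
Product: 19 (3S)-3-[3,4-dihydroxy-2-methoxy-5-(2-methylbut-3-en-2-yl)phenyl]chroman-7-ol (target CNP0167796.2)
Conditions: HCl (0.5 M) in MeOH, argon, rt to 40 °C
Reagents that add atoms: none
Why: acid-catalysed acetal exchange transfers the methoxymethyl group to methanol; dilute acid and mild temperature are chosen because the monosubstituted vinyl group protonates far more slowly than the acetal, so addition of the 4'-OH to the alkene should not compete.

**Compound list**
1 | resorcinol | Oc1cccc(O)c1 | starting material
2 | 3-(methoxymethoxy)phenol | COCOc1cccc(O)c1 | intermediate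
3 | (R)-glycidol, (2R)-oxiran-2-ylmethanol | OC[C@@H]1CO1 | starting material
4 | (S)-2-{[3-(methoxymethoxy)phenoxy]methyl}oxirane | COCOc1cccc(OC[C@@H]2CO2)c1 | intermediate
5 | 2,3-dimethoxyphenol | COc1cccc(O)c1OC | starting material
6 | (2,3-dimethoxyphenoxy)triisopropylsilane | COc1cccc(O[Si](C(C)C)(C(C)C)C(C)C)c1OC | intermediate
7 | [2,3-dimethoxy-4-(triisopropylsilyloxy)phenyl]lithium (not isolated) | [Li]c1ccc(O[Si](C(C)C)(C(C)C)C(C)C)c(OC)c1OC | intermediate
8 | (2S)-1-[2,3-dimethoxy-4-(triisopropylsilyloxy)phenyl]-3-[3-(methoxymethoxy)phenoxy]propan-2-ol | O[C@@H](Cc1ccc(O[Si](C(C)C)(C(C)C)C(C)C)c(OC)c1OC)COc1cccc(OCOC)c1 | intermediate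
9 | (2S)-1-[2,3-dimethoxy-4-(triisopropylsilyloxy)phenyl]-3-[3-(methoxymethoxy)phenoxy]propan-2-yl methanesulfonate | CS(=O)(=O)O[C@@H](Cc1ccc(O[Si](C(C)C)(C(C)C)C(C)C)c(OC)c1OC)COc1cccc(OCOC)c1 | intermediate
10 | phenonium ion pair: spirocyclopropane cyclohexadienyl cation bridging C3 and C4 (drawn as its silyloxonium form, (S) at C3, spiro carbon undefined) with methanesulfonate (not isolated) | COC1=C(OC)C(=[O+][Si](C(C)C)(C(C)C)C(C)C)C=CC12C[C@@H]2COc1cccc(OCOC)c1.CS(=O)(=O)[O-] | intermediate
11 | (3S)-3-[2,3-dimethoxy-4-(triisopropylsilyloxy)phenyl]-7-(methoxymethoxy)chromane | COc1c(O[Si](C(C)C)(C(C)C)C(C)C)ccc([C@H]2COc3cc(OCOC)ccc3C2)c1OC | intermediate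
12 | (3S)-3-(4-hydroxy-2,3-dimethoxyphenyl)-7-(methoxymethoxy)chromane | COc1c(O)ccc([C@H]2COc3cc(OCOC)ccc3C2)c1OC | intermediate
13 | prenyl bromide, 1-bromo-3-methylbut-2-ene | CC(C)=CCBr | starting material
14 | (3S)-3-[2,3-dimethoxy-4-(3-methylbut-2-enyloxy)phenyl]-7-(methoxymethoxy)chromane | COc1c(OCC=C(C)C)ccc([C@H]2COc3cc(OCOC)ccc3C2)c1OC | intermediate
15 | ortho-dienone: 2,3-dimethoxy-6-(2-methylbut-3-en-2-yl)-4-[(3S)-7-(methoxymethoxy)chroman-3-yl]cyclohexa-2,4-dienone (not isolated; C5' undefined) | C=CC(C)(C)C1C=C([C@H]2COc3cc(OCOC)ccc3C2)C(OC)=C(OC)C1=O | intermediate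
16 | (3S)-3-[4-hydroxy-2,3-dimethoxy-5-(2-methylbut-3-en-2-yl)phenyl]-7-(methoxymethoxy)chromane | C=CC(C)(C)c1cc([C@H]2COc3cc(OCOC)ccc3C2)c(OC)c(OC)c1O | intermediate
17 | ortho-quinone: 3-methoxy-6-(2-methylbut-3-en-2-yl)-4-[(3S)-7-(methoxymethoxy)chroman-3-yl]cyclohexa-3,5-diene-1,2-dione (not isolated) | C=CC(C)(C)C1=CC([C@H]2COc3cc(OCOC)ccc3C2)=C(OC)C(=O)C1=O | intermediate
18 | (3S)-3-[3,4-dihydroxy-2-methoxy-5-(2-methylbut-3-en-2-yl)phenyl]-7-(methoxymethoxy)chromane | C=CC(C)(C)c1cc([C@H]2COc3cc(OCOC)ccc3C2)c(OC)c(O)c1O | intermediate
19 | (3S)-3-[3,4-dihydroxy-2-methoxy-5-(2-methylbut-3-en-2-yl)phenyl]chroman-7-ol | C=CC(C)(C)c1cc([C@H]2COc3cc(O)ccc3C2)c(OC)c(O)c1O | target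

**Step count and risks**
Total step count: 11. Longest linear sequence: 10 steps (resorcinol: steps 1, 2, 4, 5, 6, 7, 8, 9, 10, 11); the ring B branch (steps 3, 4–11) is 9 steps.

Steps most likely to fail:

1. Step 6 (proposed new method). Several processes could compete with the intended aryl shift and closure:
 - the 2'-methoxy oxygen instead of C1' could displace the mesylate, and the oxonium ion could then lose its methyl group;
 - ring A could close on C3 or through its carbon between the two oxygens;
 - the cation could eliminate to an alkene;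
 - the MOM acetal could be lost in the fluoroalcohol.

 Fallback (known chemistry; C3 is set by catalyst control instead of by the aryl shift). It sets out from aryllithium 7, made from 6 as in step 4, and returns to the route at 11. Compound 7 is quenched with BrCF2CF2Br (THF, −78 °C) to give the aryl bromide (4-bromo-2,3-dimethoxyphenoxy)triisopropylsilane F1. Purchased 7-hydroxychroman-4-one is protected with MOMCl and i-Pr2NEt (CH2Cl2) as 7-(methoxymethoxy)chroman-4-one F2. Palladium-catalysed ketone α-arylation of F2 with F1 (Pd2(dba)3, t-Bu3P·HBF4, NaOt-Bu, toluene, 60–80 °C) should give the racemic isoflavanone 3-[2,3-dimethoxy-4-(triisopropylsilyloxy)phenyl]-7-(methoxymethoxy)chroman-4-one F3. Noyori-type asymmetric transfer hydrogenation under dynamic kinetic resolution (RuCl(p-cymene)[(S,S)-TsDPEN], HCO2H/Et3N, rt) follows; the acidic C3 epimerises faster than the ketone is reduced and hydride adds anti to ring B. It should give the cis alcohol (3S,4S)-3-[2,3-dimethoxy-4-(triisopropylsilyloxy)phenyl]-7-(methoxymethoxy)chroman-4-ol F4; the (S,S) catalyst is chosen by analogy with its (S)-selective reduction of chroman-4-one. Hydrogenolysis of the benzylic C4–OH (H2, Pd/C, EtOAc with a trace of AcOH) then gives 11.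

2. Step 9. At the temperature needed, the prenyl group could be lost by ionisation of the ether, the product could rearrange further (abnormal Claisen shift through a spirocyclopropane dienone), or the new phenol could add to the vinyl group.

 Fallback (cross-coupling instead of a sigmatropic shift). It sets out from phenol 12 and returns at 16, bypassing 13, 14 and 15. Iodination of 12 with I2 and morpholine (CH2Cl2, 0 °C) should go to C5', the only open carbon ortho to the phenoxide; the neutral diether ring A reacts far more slowly. This gives (3S)-3-(4-hydroxy-5-iodo-2,3-dimethoxyphenyl)-7-(methoxymethoxy)chromane F5. A branch-selective (γ-selective) Suzuki–Miyaura coupling of F5 with 3-methylbut-2-enylboronic acid pinacol ester (Pd(OAc)2 with a bulky dialkylbiarylphosphine chosen for γ-selectivity, K3PO4, THF/H2O, 40 °C) is a known ligand-controlled route to 1,1-dimethylallyl arenes and should give 16.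

3. Step 4. The Lewis acid could damage the MOM-bearing glycidyl ether (acetal cleavage, epoxide rearrangement), or the coupling of the hindered aryllithium could be sluggish, leaving protonated 6 and unreacted epoxide.

 Fallback (the C–C bond is made first on a simple epoxide, and O1–C2 is made last by phenoxide opening). It sets out from aryllithium 7 and phenol 2 and returns at 8; compound 4 is not used. Compound 7 is transmetalated with MgBr2·OEt2 (THF, −78 to 0 °C) to [2,3-dimethoxy-4-(triisopropylsilyloxy)phenyl]magnesium bromide F6. With catalytic CuI, F6 opens purchased (S)-epichlorohydrin (ClC[C@@H]1CO1) at its epoxide CH2 (THF, −30 °C) to give the chlorohydrin (2S)-1-chloro-3-[2,3-dimethoxy-4-(triisopropylsilyloxy)phenyl]propan-2-ol F7. NaH (THF, 0 °C) closes F7 to (2S)-2-[2,3-dimethoxy-4-(triisopropylsilyloxy)benzyl]oxirane F8. Phenol 2 with K2CO3 in DMF (80 °C) opens F8 at its terminal carbon to give 8. The carbinol carbon of epichlorohydrin is never a reaction site, and the MOM acetal never meets a Lewis acid.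

**Further compounds**
F1 | step 6 | (4-bromo-2,3-dimethoxyphenoxy)triisopropylsilane | COc1c(O[Si](C(C)C)(C(C)C)C(C)C)ccc(Br)c1OC
F2 | step 6 | 7-(methoxymethoxy)chroman-4-one | COCOc1ccc2c(c1)OCCC2=O
F3 | step 6 | rac-3-[2,3-dimethoxy-4-(triisopropylsilyloxy)phenyl]-7-(methoxymethoxy)chroman-4-one | COc1c(O[Si](C(C)C)(C(C)C)C(C)C)ccc(C2COc3cc(OCOC)ccc3C2=O)c1OC
F4 | step 6 | (3S,4S)-3-[2,3-dimethoxy-4-(triisopropylsilyloxy)phenyl]-7-(methoxymethoxy)chroman-4-ol | COc1c(O[Si](C(C)C)(C(C)C)C(C)C)ccc([C@H]2COc3cc(OCOC)ccc3[C@H]2O)c1OC
F5 | step 9 | (3S)-3-(4-hydroxy-5-iodo-2,3-dimethoxyphenyl)-7-(methoxymethoxy)chromane | COc1c(O)c(I)cc([C@H]2COc3cc(OCOC)ccc3C2)c1OC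
F6 | step 4 | [2,3-dimethoxy-4-(triisopropylsilyloxy)phenyl]magnesium bromide | Br[Mg]c1ccc(O[Si](C(C)C)(C(C)C)C(C)C)c(OC)c1OC
F7 | step 4 | (2S)-1-chloro-3-[2,3-dimethoxy-4-(triisopropylsilyloxy)phenyl]propan-2-ol | O[C@@H](Cc1ccc(O[Si](C(C)C)(C(C)C)C(C)C)c(OC)c1OC)CCl
F8 | step 4 | (2S)-2-[2,3-dimethoxy-4-(triisopropylsilyloxy)benzyl]oxirane | COc1c(O[Si](C(C)C)(C(C)C)C(C)C)ccc(C[C@H]2CO2)c1OC
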